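The whole plan depends on disconnecting the Z C1''=C2'' alkene of the C3' side chain. Because that alkene is Z, the phenolic O4' of ring A and the tertiary O3'' are close in space, and a single Ph2Si unit can span them. Ring-closing metathesis of the diene tethered in this way forms C1''=C2'' and closes an eight-membered dioxasilacycle (C3', C4', O4', Si, O3'', C3'', C2'', C1'') fused to ring A. The same operation sets the Z geometry and masks both oxygens. The precursor is a 3'-vinyl-2'-hydroxy-6'-methoxyacetophenone whose O4' carries a (1,1-dimethylallyloxy)diphenylsilyl group. The tether stays closed through an aprotic chalcone condensation and leaves under buffered fluoride.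

Key step: step 4

Remarks on the chemistry
- Assumption: iodination of the starting acetophenone is taken to follow resacetophenone and to occur mainly at C3'. An NOE between OCH3 and the remaining ring proton (H5') would confirm this before material is carried on.
- Structure check: the tethered diene and the cyclised silaketal map atom for atom onto ring A of the target, and the new ring has eight members. An eight-membered ring can hold a trans alkene, but only at a high cost in strain. The Z selectivity therefore rests on that energy gap and on reversible metathesis, not on an absolute prohibition.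
- Precursor design: the 2'-OH is left free on purpose, because it is the smallest possible neighbour for the reacting vinyl group. The ArO-SiPh2-O-tert-alkyl linkage is of the same kind as a tert-butoxydiphenylsilyl ether, so it should survive chromatography on base-washed silica.
- After ring closure, hydroxide or alkoxide in alcohol is avoided. It would open the ArO-Si bond, and the freed 4'-phenoxide would retard enolisation of the acetyl group. That phenoxide could also expel the tertiary silyloxy group through the styrene, giving an o-quinone methide that closes by an oxa-6π reaction to a 2,2-dimethylchromene. For this reason the condensation uses a lithium amide, the ring B phenol is carried as a silyl ether, and all silicon leaves in one buffered fluoride step.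

Step 1
Reactants: 1 2',4'-dihydroxy-6'-methoxyacetophenone
Product: 2 2',4'-dihydroxy-3'-iodo-6'-methoxyacetophenone
Conditions: I2 (0.4 equiv), HIO3 (0.2 equiv), EtOH/H2O 4:1, 0 °C → rt
Reagents that add atoms: iodine, [I][I]; iodic acid, OI(=O)=O
Why: Electrophilic aromatic iodination by the I2/HIO3 couple supplies exactly one iodonium equivalent with water as the only coproduct, and, as with resacetophenone under these conditions, substitution should favour C3' (ortho to both hydroxyls, para to OCH3, less crowded than C5'), while the limiting iodine charge holds back di-iodination.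

Step 2
Reactants: 2 2',4'-dihydroxy-3'-iodo-6'-methoxyacetophenone
Product: 3 3'-ethenyl-2',4'-dihydroxy-6'-methoxyacetophenone
Conditions: CH2=CHBF3K (1.5 equiv), PdCl2(dppf)·CH2Cl2 (5 mol %), Cs2CO3 (5 equiv), degassed THF/H2O 9:1, 75 °C; work-up at pH 6, trace BHT
Reagents that add atoms: potassium vinyltrifluoroborate, C=C[B-](F)(F)F.[K+]
Why: In this Suzuki–Miyaura vinylation the aryl iodide should add readily to zerovalent palladium even as its phenoxide, the slowly hydrolysing trifluoroborate keeps the vinylboron concentration low, and free phenols are tolerated in aqueous carbonate.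

Step 3
Reactants: 3 3'-ethenyl-2',4'-dihydroxy-6'-methoxyacetophenone; 4 2-methylbut-3-en-2-ol; 5 dichlorodiphenylsilane
Product: 7 1-[3-ethenyl-2-hydroxy-6-methoxy-4-({[(2-methylbut-3-en-2-yl)oxy]diphenylsilyl}oxy)phenyl]ethan-1-one, via chloro[(2-methylbut-3-en-2-yl)oxy]diphenylsilane 6 (not isolated)
Conditions: 5 (1.15 equiv), Et3N (3 equiv), DMAP (5 mol %), CH2Cl2, 0 °C, slow addition of 4 (1.2 equiv), rt; then 3 (1.0 equiv), 0 °C → rt; Et3N-washed silica
Reagents that add atoms: none
Why: In this stepwise nucleophilic substitution at silicon (mixed silaketal synthesis) the hindered tertiary alcohol should displace only one chloride, as in the preparation of tert-butoxydiphenylsilyl chloride, and the remaining Si-Cl bond is then taken by the acidic, unchelated 4'-OH, while the 2'-OH, hydrogen-bonded to the acetyl group and flanked on both sides, stays free.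

Step 4
Reactants: 7 1-[3-ethenyl-2-hydroxy-6-methoxy-4-({[(2-methylbut-3-en-2-yl)oxy]diphenylsilyl}oxy)phenyl]ethan-1-one
Product: 8 1-[(5Z)-7-hydroxy-9-methoxy-4,4-dimethyl-2,2-diphenyl-4H-1,3,2-benzodioxasilocin-8-yl]ethan-1-one (ring A fused to the eight-membered Z-dioxasilacycle)
Conditions: second-generation Grubbs catalyst (H2IMes)(PCy3)Cl2Ru=CHPh (10 mol % in two portions), degassed toluene (2 mM), 80 °C, argon sparge; Et3N-washed silica
Reagents that add atoms: none
Why: This is olefin metathesis through ruthenacyclobutanes: the catalyst should exchange first with the C3' vinyl group, a monosubstituted styrene, rather than with the alkene next to the quaternary C3'', and the resulting aryl-substituted ruthenium alkylidene then adds to the tethered 1,1-dimethylallyl alkene, cycloreversion forming C1''=C2'' and passing Ru=CH2 to the next molecule with ethylene as the only coproduct. The closest known reaction types are the temporary silicon-tethered ring-closing metathesis of mixed bis(alkoxy)silanes to seven- and eight-membered cis-dioxasilacycles and the ring-closing metathesis of 2-vinylaryl 1,1-dimethylallyl ethers to 2,2-dimethylchromenes. The single new ring (C3', C4', O4', Si, O3'', C3'', C2'', C1'') closes by intramolecular metathesis of the two terminal alkenes, and the long Si-O bonds, wide Si-O-C angles and geminal Me2C and Ph2Si substitution ease this medium-ring closure. No stereocentre is created, and the alkene geometry is controlled by the ring, because a trans alkene in this benzo-fused eight-membered ring would be so strained that a reversible metathesis should leave only the Z isomer. The selectivity needed is ring closure over cross-metathesis, and it is secured by the 2 mM dilution, by the reluctance of a di-ortho-substituted styrene and of an alkene next to a quaternary carbon to homodimerise, and by the absence of allylic hydrogens, which rules out alkene migration by ruthenium hydrides. The 2'-OH adds little bulk beside the reacting vinyl group, and its hydrogen bond to the acetyl oxygen should keep it off the metal.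

Step 5
Reactants: 9 4-hydroxybenzaldehyde
Product: 10 4-[(tert-butyldimethylsilyl)oxy]benzaldehyde
Conditions: TBSCl (1.1 equiv), imidazole (2.2 equiv), CH2Cl2, rt
Reagents that add atoms: tert-butyldimethylsilyl chloride, CC(C)(C)[Si](C)(C)Cl
Why: Standard imidazole-promoted O-silylation of a phenol removes the acidic proton that would otherwise turn the aldehyde into an unreactive phenoxide, and the group chosen falls to the same fluoride as the tether.

Step 6
Reactants: 8 1-[(5Z)-7-hydroxy-9-methoxy-4,4-dimethyl-2,2-diphenyl-4H-1,3,2-benzodioxasilocin-8-yl]ethan-1-one; 10 4-[(tert-butyldimethylsilyl)oxy]benzaldehyde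
Product: 12 (2E)-3-{4-[(tert-butyldimethylsilyl)oxy]phenyl}-1-[(5Z)-7-hydroxy-9-methoxy-4,4-dimethyl-2,2-diphenyl-4H-1,3,2-benzodioxasilocin-8-yl]prop-2-en-1-one, via racemic aldol adduct 11 (not isolated)
Conditions: 8, LiN(SiMe3)2 (2.2 equiv), THF, −78 °C; 10 (1.2 equiv), −78 °C → rt, dark; pH 7 phosphate buffer, 0 °C
Reagents that add atoms: none
Why: This directed Claisen–Schmidt (aldol) condensation runs through the lithium phenoxide-enolate dianion of a 2'-hydroxyacetophenone, the bulky non-nucleophilic amide should leave both aryl silyl ethers intact, E1cB loss of LiOH from the aldolate on warming gives the conjugated and thermodynamically preferred E enone, the transient carbinol centre of 11 is erased, and any silyl group lost after C-C bond formation does no harm because step 7 removes them all.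

Step 7
Reactants: 12 (2E)-3-{4-[(tert-butyldimethylsilyl)oxy]phenyl}-1-[(5Z)-7-hydroxy-9-methoxy-4,4-dimethyl-2,2-diphenyl-4H-1,3,2-benzodioxasilocin-8-yl]prop-2-en-1-one
Product: 13 (2E)-1-{2,4-dihydroxy-3-[(1Z)-3-hydroxy-3-methylbut-1-en-1-yl]-6-methoxyphenyl}-3-(4-hydroxyphenyl)prop-2-en-1-one
Conditions: Bu4NF (4 equiv), AcOH (4 equiv), THF, 0 °C, dark; pH 7 buffer work-up
Reagents that add atoms: none
Why: Fluoride-driven desilylation cleaves all three Si-O bonds through formation of strong Si-F bonds, and the acetate buffer keeps the medium free both of phenoxide (flavanone closure, expulsion of the tertiary oxygen) and of strong acid (ionisation of the tertiary allylic alcohol towards the chromene), so neither alkene geometry should be touched.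

Compound list
1 | 2',4'-dihydroxy-6'-methoxyacetophenone | CC(=O)c1c(O)cc(O)cc1OC | starting material
2 | 2',4'-dihydroxy-3'-iodo-6'-methoxyacetophenone | Ic1c(O)cc(OC)c(C(C)=O)c1O | intermediate
3 | 3'-ethenyl-2',4'-dihydroxy-6'-methoxyacetophenone | CC(=O)c1c(OC)cc(O)c(C=C)c1O | intermediate
4 | 2-methylbut-3-en-2-ol | CC(C)(O)C=C | starting material
5 | dichlorodiphenylsilane | Cl[Si](Cl)(c1ccccc1)c1ccccc1 | starting material
6 | chloro[(2-methylbut-3-en-2-yl)oxy]diphenylsilane | C=CC(C)(C)O[Si](Cl)(c1ccccc1)c1ccccc1 | intermediate
7 | 1-[3-ethenyl-2-hydroxy-6-methoxy-4-({[(2-methylbut-3-en-2-yl)oxy]diphenylsilyl}oxy)phenyl]ethan-1-one | CC(=O)c1c(OC)cc(O[Si](c2ccccc2)(c2ccccc2)OC(C)(C)C=C)c(C=C)c1O | intermediate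
8 | 1-[(5Z)-7-hydroxy-9-methoxy-4,4-dimethyl-2,2-diphenyl-4H-1,3,2-benzodioxasilocin-8-yl]ethan-1-one | CC(=O)c1c(OC)cc2O[Si](c3ccccc3)(c3ccccc3)OC(C)(C)/C=C\c2c1O | intermediate
9 | 4-hydroxybenzaldehyde | O=Cc1ccc(O)cc1 | starting material
10 | 4-[(tert-butyldimethylsilyl)oxy]benzaldehyde | O=Cc1ccc(O[Si](C)(C)C(C)(C)C)cc1 | intermediate
11 | racemic 3-{4-[(tert-butyldimethylsilyl)oxy]phenyl}-3-hydroxy-1-[(5Z)-7-hydroxy-9-methoxy-4,4-dimethyl-2,2-diphenyl-4H-1,3,2-benzodioxasilocin-8-yl]propan-1-one | COc1cc2O[Si](c3ccccc3)(c3ccccc3)OC(C)(C)/C=C\c2c(O)c1C(=O)CC(O)c1ccc(O[Si](C)(C)C(C)(C)C)cc1 | intermediate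
12 | (2E)-3-{4-[(tert-butyldimethylsilyl)oxy]phenyl}-1-[(5Z)-7-hydroxy-9-methoxy-4,4-dimethyl-2,2-diphenyl-4H-1,3,2-benzodioxasilocin-8-yl]prop-2-en-1-one | COc1cc2O[Si](c3ccccc3)(c3ccccc3)OC(C)(C)/C=C\c2c(O)c1C(=O)/C=C/c1ccc(O[Si](C)(C)C(C)(C)C)cc1 | intermediate
13 | (2E)-1-{2,4-dihydroxy-3-[(1Z)-3-hydroxy-3-methylbut-1-en-1-yl]-6-methoxyphenyl}-3-(4-hydroxyphenyl)prop-2-en-1-one | COc1cc(O)c(/C=C\C(C)(C)O)c(O)c1C(=O)/C=C/c1ccc(O)cc1 | target

Total step count: 7. Compound 10 is also sold, which would save step 5.
Longest linear sequence: 6 (steps 1, 2, 3, 4, 6, 7). Step 5 is a side branch.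

Steps most likely to fail

Step 4.
- What may go wrong: the ring closure may stall because both alkenes are crowded, the ortho oxygens may hold the ruthenium alkylidene in an unproductive chelate, or intermolecular metathesis may compete.
- Fallback: the Z alkene is made by alkyne semihydrogenation and the silicon is installed afterwards. The fallback sets out from 2.
- Both phenols are acetylated (Ac2O, pyridine, DMAP) to 2',4'-diacetoxy-3'-iodo-6'-methoxyacetophenone F1, which blocks benzofuran formation.
- Sonogashira coupling with 2-methylbut-3-yn-2-ol (PdCl2(PPh3)2, CuI, Et3N) should give the arylalkyne 2',4'-diacetoxy-3'-(3-hydroxy-3-methylbut-1-yn-1-yl)-6'-methoxyacetophenone F2.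
- Hydrogenation over Pd/CaCO3 poisoned with Pb(OAc)2, with quinoline, should stop at the cis alkene 2',4'-diacetoxy-3'-[(1Z)-3-hydroxy-3-methylbut-1-en-1-yl]-6'-methoxyacetophenone F3.
- K2CO3 in MeOH at 0 °C, followed by an NH4Cl quench, frees 2',4'-dihydroxy-3'-[(1Z)-3-hydroxy-3-methylbut-1-en-1-yl]-6'-methoxyacetophenone F4.
- Treatment with 5 and imidazole in dilute CH2Cl2 silylates the unchelated 4'-OH first and then closes onto the tertiary hydroxyl. This rejoins the route at 8.

Step 6.
- What may go wrong: hydroxide loss from the lithium aldolate may be incomplete, retro-aldol cleavage may occur on warming, liberated hydroxide may strip silyl groups too early, or the 2'-phenoxide may add to the new enone.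
- Fallback: addition and elimination are separated. The fallback sets out from 8 and 10.
- The aldol addition is quenched at −78 °C with AcOH in THF so that 11 is isolated.
- The secondary benzylic hydroxyl of 11 is acetylated (Ac2O 1.1 equiv, Et3N, DMAP, CH2Cl2, 0 °C) to the β-acetoxy ketone F5.
- DBU in CH2Cl2 then eliminates acetate by E1cB. This rejoins the route at 12.

Step 2.
- What may go wrong: protodeiodination of the electron-rich iodoresorcinol may occur, oxidative addition of its phenoxide may be sluggish, and the regiochemistry of step 1 carries over as an uncertainty.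
- Fallback: the vinyl group is built from a formyl group without any halide. The fallback sets out from 1.
- Vilsmeier–Haack formylation (POCl3, DMF, EtOAc, 0 °C → rt, then water) should give 3-acetyl-2,6-dihydroxy-4-methoxybenzaldehyde F6, whose aldehyde is hydrogen-bonded by both flanking hydroxyls.
- Wittig methylenation with excess Ph3P=CH2 (from Ph3PCH3Br and KOtBu, 3.5 equiv, THF, 0 °C → rt) should take the aldehyde selectively, because the hindered, chelated ketone is inert. This rejoins the route at 3.

Further compounds
F1 | step 4 | 2',4'-diacetoxy-3'-iodo-6'-methoxyacetophenone | Ic1c(OC(C)=O)cc(OC)c(C(C)=O)c1OC(C)=O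
F2 | step 4 | 2',4'-diacetoxy-3'-(3-hydroxy-3-methylbut-1-yn-1-yl)-6'-methoxyacetophenone | CC(=O)c1c(OC)cc(OC(C)=O)c(C#CC(C)(C)O)c1OC(C)=O
F3 | step 4 | 2',4'-diacetoxy-3'-[(1Z)-3-hydroxy-3-methylbut-1-en-1-yl]-6'-methoxyacetophenone | CC(=O)c1c(OC)cc(OC(C)=O)c(/C=C\C(C)(C)O)c1OC(C)=O
F4 | step 4 | 2',4'-dihydroxy-3'-[(1Z)-3-hydroxy-3-methylbut-1-en-1-yl]-6'-methoxyacetophenone | CC(=O)c1c(OC)cc(O)c(/C=C\C(C)(C)O)c1O
F5 | step 6 | racemic β-acetoxy ketone, the O-acetate of 11 at its benzylic carbinol | COc1cc2O[Si](c3ccccc3)(c3ccccc3)OC(C)(C)/C=C\c2c(O)c1C(=O)CC(OC(C)=O)c1ccc(O[Si](C)(C)C(C)(C)C)cc1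
F6 | step 2 | 3-acetyl-2,6-dihydroxy-4-methoxybenzaldehyde | CC(=O)c1c(OC)cc(O)c(C=O)c1O
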